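**Retrosynthetic overview**

1. Target 12 ← desilylation of the 7-O-TBS flavanone 11, whose C2 (S) configuration is fixed by a catalyst-controlled kinetic resolution (asymmetric transfer hydrogenation) of racemic 10.
2. The racemic flavanone C-ring (the only ring formed) ← intramolecular oxa-Michael closure (O1–C2 bond) of 2'-hydroxychalcone 7.
3. Chalcone 7 ← intermolecular Claisen–Schmidt crossed aldol condensation of aryl methyl ketone 5 with aldehyde 3; this is the key C–C bond (C2–C3 of the flavanone).
4. Aldehyde 3 ← 4-hydroxybenzaldehyde + geranyl bromide; ketone 5 ← 2',4'-dihydroxyacetophenone (4'-O-THP).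
5. Ring order: the A and B rings are bought; the pyranone C-ring is closed in step 4; the stereocentre is fixed in step 7.

Assumption: the target is (2S)-7-hydroxy-4'-(geranyloxy)flavanone (C2 = S as read from the SMILES; geranyl = (2E)-3,7-dimethylocta-2,6-dien-1-yl), and geranyl bromide is bought as the pure (E)-isomer.

**Step 1**
Reactants: 1 4-hydroxybenzaldehyde; 2 geranyl bromide
Product: 3 4-(geranyloxy)benzaldehyde
Conditions: K2CO3 (1.5 equiv), DMF, rt, 12 h
Reagents that add atoms: none
Why: Williamson ether synthesis, a clean SN2 of the phenoxide on the primary allylic bromide that keeps the (E)-alkene and installs the acid-sensitive geranyl ether before any step that could disturb it.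

**Step 2**
Reactants: 4 2',4'-dihydroxyacetophenone
Product: 5 2'-hydroxy-4'-(tetrahydropyran-2-yloxy)acetophenone
Conditions: 3,4-dihydro-2H-pyran (1.5 equiv), PPTS (0.1 equiv), CH2Cl2, rt, 5 h
Reagents that add atoms: 3,4-dihydro-2H-pyran, C1=COCCC1
Why: Acid-catalysed acetalisation (THP protection) goes selectively at the 4'-OH because the 2'-OH is hydrogen-bonded to the carbonyl, and the THP ether survives the hydroxide of the next step.

**Step 3**
Reactants: 5 2'-hydroxy-4'-(tetrahydropyran-2-yloxy)acetophenone; 3 4-(geranyloxy)benzaldehyde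
Product: 7 (E)-4-(geranyloxy)-2'-hydroxy-4'-(tetrahydropyran-2-yloxy)chalcone, via β-hydroxy ketone 6 (not isolated)
Conditions: KOH (50% aq., excess), EtOH, 0 °C to rt, 36 h; cold NH4Cl/AcOH quench to pH 6–7
Reagents that add atoms: none
Why: Claisen–Schmidt crossed aldol condensation: the ketone enolate adds to the non-enolisable aldehyde and E1cB dehydration of aldol 6 gives the conjugated (E)-chalcone, with the THP and geranyl ethers inert to base (any flavanone 8 already formed converges in step 4).

**Step 4**
Reactants: 7 (E)-4-(geranyloxy)-2'-hydroxy-4'-(tetrahydropyran-2-yloxy)chalcone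
Product: 8 rac-4'-(geranyloxy)-7-(tetrahydropyran-2-yloxy)flavanone
Conditions: NaOAc (5 equiv), EtOH, reflux, 24–48 h; recovered 7 recycled
Reagents that add atoms: none
Why: Intramolecular oxa-Michael addition (6-endo closure of the 2'-phenol onto the enone) under weakly basic equilibrium conditions forms the pyranone ring; C2 is formed racemic on purpose and resolved later.

**Step 5**
Reactants: 8 rac-4'-(geranyloxy)-7-(tetrahydropyran-2-yloxy)flavanone
Product: 9 rac-4'-(geranyloxy)-7-hydroxyflavanone
Conditions: PPTS (0.2 equiv), MeOH, 45 °C, 3 h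
Reagents that add atoms: none
Why: Mild acid-catalysed transacetalisation to methanol removes the phenolic THP group (and its extra stereocentre) at a pH too weak to ionise the geranyl aryl ether or open the flavanone.

**Step 6**
Reactants: 9 rac-4'-(geranyloxy)-7-hydroxyflavanone
Product: 10 rac-7-(tert-butyldimethylsilyloxy)-4'-(geranyloxy)flavanone
Conditions: TBSCl (1.3 equiv), imidazole (2.5 equiv), CH2Cl2, 0 °C to rt, 2 h
Reagents that add atoms: tert-butyldimethylsilyl chloride (TBSCl), CC(C)(C)[Si](C)(C)Cl
Why: Standard silylation of the only free phenol gives a single racemate whose protecting group tolerates formic acid/triethylamine and can later be removed without acid or free base.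

**Step 7**
Reactants: 10 rac-7-(tert-butyldimethylsilyloxy)-4'-(geranyloxy)flavanone
Product: 11 (2S)-7-(tert-butyldimethylsilyloxy)-4'-(geranyloxy)flavanone
Conditions: Cp*RhCl[(R,R)-TsDPEN] (1 mol %), HCO2H/Et3N (5:2), EtOAc, rt, stopped at 52–55% conversion (chiral HPLC); chromatography
Reagents that add atoms: none
Why: Noyori–Ikariya asymmetric transfer hydrogenation run as a kinetic resolution: the (R,R)-catalyst makes a 4R carbinol, which is the matched cis-selective reduction only for the (R)-ketone, so the (R)-enantiomer is drained to the cis-(2R,4R)-flavan-4-ol while (S)-ketone 11 remains at ≥99% ee with C2 untouched in the weakly acidic medium; isolated alkenes are not reduced.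

**Step 8**
Reactants: 11 (2S)-7-(tert-butyldimethylsilyloxy)-4'-(geranyloxy)flavanone
Product: 12 (2S)-4'-(geranyloxy)-7-hydroxyflavanone
Conditions: TBAF (1.1 equiv), AcOH (1.5 equiv), THF, 0 °C, 30 min
Reagents that add atoms: none
Why: Fluoride-mediated desilylation of the aryl silyl ether, buffered with acetic acid so that no free base can trigger E1cB ring opening (retro-oxa-Michael) and racemise C2; the geranyl ether is inert.

**Compound list**

1 | 4-hydroxybenzaldehyde | O=Cc1ccc(O)cc1 | starting material
2 | geranyl bromide, (2E)-1-bromo-3,7-dimethylocta-2,6-diene | CC(C)=CCC/C(C)=C/CBr | starting material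
3 | 4-(geranyloxy)benzaldehyde, 4-[(2E)-3,7-dimethylocta-2,6-dien-1-yloxy]benzaldehyde | CC(C)=CCC/C(C)=C/COc1ccc(C=O)cc1 | intermediate
4 | 2',4'-dihydroxyacetophenone, 1-(2,4-dihydroxyphenyl)ethan-1-one | CC(=O)c1ccc(O)cc1O | starting material
5 | 2'-hydroxy-4'-(tetrahydropyran-2-yloxy)acetophenone (racemic acetal carbon) | CC(=O)c1ccc(OC2CCCCO2)cc1O | intermediate
6 | β-hydroxy ketone (aldol adduct), 3-[4-(geranyloxy)phenyl]-3-hydroxy-1-[2-hydroxy-4-(tetrahydropyran-2-yloxy)phenyl]propan-1-one, racemic | CC(C)=CCC/C(C)=C/COc1ccc(C(O)CC(=O)c2ccc(OC3CCCCO3)cc2O)cc1 | intermediate (not isolated)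
7 | (E)-4-(geranyloxy)-2'-hydroxy-4'-(tetrahydropyran-2-yloxy)chalcone, (E)-3-[4-(geranyloxy)phenyl]-1-[2-hydroxy-4-(tetrahydropyran-2-yloxy)phenyl]prop-2-en-1-one | CC(C)=CCC/C(C)=C/COc1ccc(/C=C/C(=O)c2ccc(OC3CCCCO3)cc2O)cc1 | intermediate
8 | rac-4'-(geranyloxy)-7-(tetrahydropyran-2-yloxy)flavanone, 2-[4-(geranyloxy)phenyl]-7-(tetrahydropyran-2-yloxy)chroman-4-one, racemic at C2, both acetal epimers | CC(C)=CCC/C(C)=C/COc1ccc(C2CC(=O)c3ccc(OC4CCCCO4)cc3O2)cc1 | intermediate
9 | rac-4'-(geranyloxy)-7-hydroxyflavanone, 2-[4-(geranyloxy)phenyl]-7-hydroxychroman-4-one, racemic | CC(C)=CCC/C(C)=C/COc1ccc(C2CC(=O)c3ccc(O)cc3O2)cc1 | intermediate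
10 | rac-7-(tert-butyldimethylsilyloxy)-4'-(geranyloxy)flavanone, racemic | CC(C)=CCC/C(C)=C/COc1ccc(C2CC(=O)c3ccc(O[Si](C)(C)C(C)(C)C)cc3O2)cc1 | intermediate
11 | (2S)-7-(tert-butyldimethylsilyloxy)-4'-(geranyloxy)flavanone | CC(C)=CCC/C(C)=C/COc1ccc([C@@H]2CC(=O)c3ccc(O[Si](C)(C)C(C)(C)C)cc3O2)cc1 | intermediate
12 | (2S)-4'-(geranyloxy)-7-hydroxyflavanone, (2S)-2-{4-[(2E)-3,7-dimethylocta-2,6-dien-1-yloxy]phenyl}-7-hydroxy-2,3-dihydro-4H-chromen-4-one | CC(C)=CCC/C(C)=C/COc1ccc([C@@H]2CC(=O)c3ccc(O)cc3O2)cc1 | target

**Step count**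

Total steps: 8. Longest linear sequence: 7 steps (4 → 5 → 7 → 8 → 9 → 10 → 11 → 12; the branch from 1 through 3 is equally long).

**Three steps most likely to fail, with fallbacks**

Step 7 (kinetic resolution; the selectivity factor on this 7-silyloxy substrate may be too low for ≥99% ee at useful recovery). The fallback leaves catalytic resolution for physical enantiomer separation. It sets out from racemic 10 and comes back to the route at 11. Racemic 10 is resolved by preparative chiral SFC or HPLC on an amylose tris(3,5-dimethylphenylcarbamate) phase (heptane/2-propanol or CO2/MeOH). The (S)-enantiomer is collected and is identical with 11; it is assigned by CD (positive n→π* Cotton effect near 330 nm and negative band near 290 nm for 2S flavanones).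

Step 4 (oxa-Michael closure; the chalcone/flavanone equilibrium may lie unfavourably because the 4-alkoxy B-ring stabilises the chalcone). The fallback closes the O1–C2 bond by substitution at the carbinol carbon instead of conjugate addition. It sets out from 5 (together with 3) and comes back at 8. Ketone 5 is converted to its dianion (LDA, 2.2 equiv, THF, −78 °C) and treated with aldehyde 3. A cold AcOH quench allows the β-hydroxy ketone (aldol adduct) 6 to be isolated instead of dehydrated. Intramolecular Mitsunobu etherification of 6 (PPh3, DIAD, THF, 0 °C) then gives the racemic flavanone 8 directly. Any chalcone 7 formed by elimination is separated and returned to step 4.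

Step 8 (final desilylation; risk of partial ring opening and racemisation if the fluoride step is not kept buffered). The fallback changes the protecting-group strategy so that the last deprotection is enzymatic at neutral pH. It sets out from 9 and comes back at 12. Phenol 9 is acetylated (Ac2O, pyridine, cat. DMAP, CH2Cl2, 0 °C) to rac-7-acetoxy-4'-(geranyloxy)flavanone F1. F1 is resolved by the same Cp*RhCl[(R,R)-TsDPEN]/HCO2H–Et3N transfer hydrogenation, giving (2S)-7-acetoxy-4'-(geranyloxy)flavanone F2 after chromatography. The acetate of F2 is removed by lipase-catalysed alcoholysis (Candida antarctica lipase B, n-BuOH, MTBE, 40 °C) to give 12 without acid, base or fluoride.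

**Further compounds**

F0 | step 7 | none | none
F0 | step 4 | none | none
F1 | step 8 | rac-7-acetoxy-4'-(geranyloxy)flavanone, 2-[4-(geranyloxy)phenyl]-4-oxochroman-7-yl acetate, racemic | CC(C)=CCC/C(C)=C/COc1ccc(C2CC(=O)c3ccc(OC(C)=O)cc3O2)cc1
F2 | step 8 | (2S)-7-acetoxy-4'-(geranyloxy)flavanone, (2S)-2-[4-(geranyloxy)phenyl]-4-oxochroman-7-yl acetate | CC(C)=CCC/C(C)=C/COc1ccc([C@@H]2CC(=O)c3ccc(OC(C)=O)cc3O2)cc1
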